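## Retrosynthetic overview
1. Target ⇒ protected oxepine ester. Forward: (E)-selective allylic C–H oxidation of the prenyl terminus, then one fluoride step that frees both phenols and the acid.
2. Key disconnection O1–C2. The oxepine (ring A) is the only ring to be built, since the arene is bought. It opens to a (Z)-allylic alcohol tethered to an aroylacrylate. Forward: an enantioselective 7-exo oxa-Michael closure forms the ring and sets C-2 in one step.
3. Aroylacrylate C=C ⇒ Wittig reaction of an α-keto ester with an aroylmethylene ylide made from methyl 2,5-dihydroxybenzoate.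
4. C4–C5 ⇒ Heck coupling with redox isomerisation of a (Z)-vinyl iodide and a vinylglycolate ester.
5. (Z)-Vinyl iodide ⇒ propargyl alcohol + homoprenyl Grignard reagent + iodine (hydroxyl-directed anti-carbomagnesiation).

Assumption: the SMILES is read as (2R) at the oxepine C-2 and (E) in the side chain; 1 and racemic 6 are bought as such.

## Route

Step 1
Reactants: 1 5-bromo-2-methylpent-2-ene; 2 prop-2-yn-1-ol
Product: 5 (2Z)-3-iodo-2-(4-methylpent-3-en-1-yl)prop-2-en-1-ol, via homoprenylmagnesium bromide 3 (not isolated), via vinylmagnesium alkoxide chelate 4 (not isolated)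
Conditions: 1 (2.4 equiv), Mg, Et2O, reflux; 2 (1.0 equiv), CuI (10 mol %), Et2O, −10 °C → rt, 12 h; I2, Et2O, −40 → 0 °C; aq. NH4Cl
Reagents that add atoms: iodine, I-I
Why: Hydroxyl-directed copper-catalysed anti-carbomagnesiation puts the alkyl group on C-2 and magnesium on C-3 cis to CH2O in a five-membered chelate, so iodinolysis with retention fixes the (Z)-trisubstituted alkene that later becomes the ring olefin.

Step 2
Reactants: 6 methyl 2-hydroxybut-3-enoate (racemic); 7 2-(trimethylsilyl)ethanol
Product: 8 2-(trimethylsilyl)ethyl 2-hydroxybut-3-enoate (racemic)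
Conditions: Ti(OiPr)4 (10 mol %), toluene, 90 °C, MeOH distilled off
Reagents that add atoms: none
Why: Titanate-catalysed transesterification driven by removal of methanol installs a fluoride-labile ester, so no hydroxide is needed once the base-sensitive β-alkoxy ketone exists.

Step 3
Reactants: 5 (2Z)-3-iodo-2-(4-methylpent-3-en-1-yl)prop-2-en-1-ol; 8 2-(trimethylsilyl)ethyl 2-hydroxybut-3-enoate
Product: 9 2-(trimethylsilyl)ethyl (5Z)-6-(hydroxymethyl)-10-methyl-2-oxoundeca-5,9-dienoate
Conditions: Pd(OAc)2 (5 mol %), n-Bu4NCl, NaHCO3, DMF, 35 °C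
Reagents that add atoms: none
Why: In this Heck reaction under Jeffery conditions the alkenylpalladium species adds to the terminal carbon of the secondary allylic alcohol, β-hydride elimination toward the carbinol C–H gives an enol that tautomerises to the α-keto ester, and the (Z)-geometry of the iodide is retained.

Step 4
Reactants: 10 methyl 2,5-dihydroxybenzoate
Product: 11 methyl 2,5-bis[(tert-butyldimethylsilyl)oxy]benzoate
Conditions: TBSCl (2.5 equiv), imidazole, DMF, rt → 40 °C
Reagents that add atoms: tert-butyldimethylsilyl chloride, CC(C)(C)[Si](C)(C)Cl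
Why: Standard silylation masks both phenols; the ortho-phenol would otherwise out-compete the alcohol in step 7 by closing to a chromanone.

Step 5
Reactants: 11 methyl 2,5-bis[(tert-butyldimethylsilyl)oxy]benzoate; 12 methyltriphenylphosphonium bromide
Product: 14 1-{2,5-bis[(tert-butyldimethylsilyl)oxy]phenyl}-2-(triphenyl-λ5-phosphanylidene)ethan-1-one, via methylidenetriphenylphosphorane 13 (not isolated)
Conditions: 12 (2.2 equiv), n-BuLi (2.1 equiv), THF, 0 °C; then 11, 0 → 45 °C
Reagents that add atoms: none
Why: The ester acylates the non-stabilised ylide and a second equivalent of ylide deprotonates the acylphosphonium salt (transylidation) to give the stabilised aroyl ylide, while the sparingly soluble LiOMe by-product leaves the aryl silyl ethers alone.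

Step 6
Reactants: 9 2-(trimethylsilyl)ethyl (5Z)-6-(hydroxymethyl)-10-methyl-2-oxoundeca-5,9-dienoate; 14 aroylmethylene ylide
Product: 15 2-(trimethylsilyl)ethyl (2E,5Z)-2-(2-{2,5-bis[(tert-butyldimethylsilyl)oxy]phenyl}-2-oxoethylidene)-6-(hydroxymethyl)-10-methylundeca-5,9-dienoate
Conditions: toluene, 80 °C, 24 h; chromatography removes the minor (2Z)-isomer
Reagents that add atoms: none
Why: The Wittig olefination of the activated α-keto ester carbonyl with a stabilised ylide places the aroyl group trans to the ester, fixes the C=C position without ambiguity, and is neutral enough to leave the free alcohol and the γ-CH2 untouched.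

Step 7 (key step)
Reactants: 15 (2E,5Z)-hydroxy aroylacrylate
Product: 16 2-(trimethylsilyl)ethyl (2R)-2-(2-{2,5-bis[(tert-butyldimethylsilyl)oxy]phenyl}-2-oxoethyl)-6-(4-methylpent-3-en-1-yl)-2,3,4,7-tetrahydrooxepine-2-carboxylate
Conditions: squaramide from 9-amino(9-deoxy)epiquinine or -epiquinidine and 3,5-bis(trifluoromethyl)aniline (10 mol %; the pseudoenantiomer that furnishes the 2R configuration), cyclopentyl methyl ether (0.02 M), 4 Å MS, 0 → 25 °C
Reagents that add atoms: none
Why: Proposed new method: organocatalytic enantioselective 7-exo-trig oxa-Michael cyclisation onto a β-alkoxycarbonyl-β-alkyl aryl enone; the squaramide NH pair binds the aryl ketone oxygen of an already doubly activated, fumaroyl-type C=C while the quinuclidine nitrogen acts as general base on the primary allylic OH, the (Z)-alkene holds that oxygen within reach of C-2 so that it attacks the Re face of C-2 (CO2R > C=C > CH2) through a chair-like seven-membered transition state, the enol is protonated by the quinuclidinium ion, and this single step makes the O1–C2 bond, closes ring A and sets (R)-C2, the amine being too weak to remove the γ-H at C-3 and shift the enone out of conjugation; the closest known reaction type is the bifunctional aminothiourea/squaramide-catalysed cycloetherification of ε- and ζ-hydroxy aryl enones to 2-substituted tetrahydrofurans and tetrahydropyrans, not yet shown for seven-membered rings or for fully substituted α-alkoxy ester centres.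

Step 8
Reactants: 16 (2R)-oxepine ester
Product: 17 2-(trimethylsilyl)ethyl (2R)-2-(2-{2,5-bis[(tert-butyldimethylsilyl)oxy]phenyl}-2-oxoethyl)-6-[(3E)-5-hydroxy-4-methylpent-3-en-1-yl]-2,3,4,7-tetrahydrooxepine-2-carboxylate
Conditions: SeO2 (0.3 equiv), t-BuOOH (3 equiv, decane), salicylic acid (10 mol %), CH2Cl2, 0 °C → rt, stopped at about 70 % conversion, 16 recycled
Reagents that add atoms: tert-butyl hydroperoxide, CC(C)(C)OO (terminal oxygen source, relayed through SeO2, O=[Se]=O)
Why: The Riley allylic oxidation (ene reaction followed by a [2,3]-sigmatropic shift) hydroxylates the (E)-methyl of the electron-rich gem-dimethyl alkene, whereas the ring alkene is deactivated by its allylic oxygen, as is the 2,3-alkene of geranyl acetate; C-2 is not touched.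

Step 9
Reactants: 17 protected (2R,3E)-allylic alcohol
Product: 18 (2R)-2-[2-(2,5-dihydroxyphenyl)-2-oxoethyl]-6-[(3E)-5-hydroxy-4-methylpent-3-en-1-yl]-2,3,4,7-tetrahydrooxepine-2-carboxylic acid (CNP0570804.1)
Conditions: TASF (4 equiv), DMF, 0 °C → rt, argon; 0.1 M HCl work-up
Reagents that add atoms: none
Why: Fluoride cleaves both aryl silyl ethers and fragments the 2-(trimethylsilyl)ethyl ester by β-elimination in one mild operation, without hydroxide or heat, so the β-alkoxy ketone does not undergo retro-Michael opening and C-2 keeps its configuration.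

## Compound list
1 | 5-bromo-2-methylpent-2-ene | CC(C)=CCCBr | starting material
2 | prop-2-yn-1-ol | C#CCO | starting material
3 | (4-methylpent-3-en-1-yl)magnesium bromide | CC(C)=CCC[Mg]Br | intermediate
4 | 4-(4-methylpent-3-en-1-yl)-2,5-dihydro-1,2-oxamagnesole (vinylmagnesium alkoxide chelate) | CC(C)=CCCC1=C[Mg]OC1 | intermediate
5 | (2Z)-3-iodo-2-(4-methylpent-3-en-1-yl)prop-2-en-1-ol | OC/C(CCC=C(C)C)=C\I | intermediate
6 | methyl 2-hydroxybut-3-enoate (racemic) | C=CC(O)C(=O)OC | starting material
7 | 2-(trimethylsilyl)ethanol | C[Si](C)(C)CCO | starting material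
8 | 2-(trimethylsilyl)ethyl 2-hydroxybut-3-enoate (racemic) | C=CC(O)C(=O)OCC[Si](C)(C)C | intermediate
9 | 2-(trimethylsilyl)ethyl (5Z)-6-(hydroxymethyl)-10-methyl-2-oxoundeca-5,9-dienoate | OC/C(CCC=C(C)C)=C\CCC(=O)C(=O)OCC[Si](C)(C)C | intermediate
10 | methyl 2,5-dihydroxybenzoate | COC(=O)c1cc(O)ccc1O | starting material
11 | methyl 2,5-bis[(tert-butyldimethylsilyl)oxy]benzoate | COC(=O)c1cc(O[Si](C)(C)C(C)(C)C)ccc1O[Si](C)(C)C(C)(C)C | intermediate
12 | methyltriphenylphosphonium bromide | C[P+](c1ccccc1)(c1ccccc1)c1ccccc1.[Br-] | starting material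
13 | methylidenetriphenylphosphorane | C=P(c1ccccc1)(c1ccccc1)c1ccccc1 | intermediate
14 | 1-{2,5-bis[(tert-butyldimethylsilyl)oxy]phenyl}-2-(triphenyl-λ5-phosphanylidene)ethan-1-one | O=C(C=P(c1ccccc1)(c1ccccc1)c1ccccc1)c1cc(O[Si](C)(C)C(C)(C)C)ccc1O[Si](C)(C)C(C)(C)C | intermediate
15 | 2-(trimethylsilyl)ethyl (2E,5Z)-2-(2-{2,5-bis[(tert-butyldimethylsilyl)oxy]phenyl}-2-oxoethylidene)-6-(hydroxymethyl)-10-methylundeca-5,9-dienoate | O=C(c1cc(O[Si](C)(C)C(C)(C)C)ccc1O[Si](C)(C)C(C)(C)C)/C=C(\CC/C=C(\CO)CCC=C(C)C)C(=O)OCC[Si](C)(C)C | intermediate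
16 | 2-(trimethylsilyl)ethyl (2R)-2-(2-{2,5-bis[(tert-butyldimethylsilyl)oxy]phenyl}-2-oxoethyl)-6-(4-methylpent-3-en-1-yl)-2,3,4,7-tetrahydrooxepine-2-carboxylate | CC(C)=CCCC1=CCC[C@@](CC(=O)c2cc(O[Si](C)(C)C(C)(C)C)ccc2O[Si](C)(C)C(C)(C)C)(C(=O)OCC[Si](C)(C)C)OC1 | intermediate
17 | 2-(trimethylsilyl)ethyl (2R)-2-(2-{2,5-bis[(tert-butyldimethylsilyl)oxy]phenyl}-2-oxoethyl)-6-[(3E)-5-hydroxy-4-methylpent-3-en-1-yl]-2,3,4,7-tetrahydrooxepine-2-carboxylate | C/C(=C\CCC1=CCC[C@@](CC(=O)c2cc(O[Si](C)(C)C(C)(C)C)ccc2O[Si](C)(C)C(C)(C)C)(C(=O)OCC[Si](C)(C)C)OC1)CO | intermediate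
18 | (2R)-2-[2-(2,5-dihydroxyphenyl)-2-oxoethyl]-6-[(3E)-5-hydroxy-4-methylpent-3-en-1-yl]-2,3,4,7-tetrahydrooxepine-2-carboxylic acid | C/C(=C\CCC1=CCC[C@@](CC(=O)c2cc(O)ccc2O)(C(=O)O)OC1)CO | target

## Count and risks
Total step count: 9. Longest linear sequence: 6 (steps 1, 3, 6, 7, 8, 9).

**Step 7 (the new reaction).** There are four risks:
- The ring–chain equilibrium may be incomplete for a seven-membered ring bearing a fully substituted carbon.
- The enone may drift to the β,γ-unsaturated ester, which would close 6-exo at C-3 instead.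
- The ee may be low.
- The facial sense depends on which pseudoenantiomeric squaramide is used. One calibration run settles the choice.

The fallback uses known chemistry, sets out from 15 and comes back at 16. Compound 15 is closed with an achiral base (DBU 10 mol % or KOt-Bu 5 mol %, THF, −20 °C). This is an ordinary base-mediated intramolecular oxa-Michael addition and gives the racemic oxepine ester F1. Preparative chromatography on a chiral stationary phase (supercritical CO2/MeOH, amylose carbamate column) gives 16 and the (2S)-enantiomer F2. F2 is returned to the DBU equilibration, where retro-Michael opening to 15 and re-closure racemise it, and is then resolved again.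

**Step 3 (Heck coupling).** β-Hydride elimination may go toward the doubly allylic CH2 and give a dienol, a π-allylpalladium species may form, or the α-keto ester may condense with itself. The fallback sets out from 8 and 5 and comes back at 9.
- Compound 8 is hydroborated with 9-BBN-H (2.2 equiv, THF, rt) to the bis(boryl) butanoate F3.
- F3 is coupled with 5 in a B-alkyl Suzuki–Miyaura reaction (PdCl2(dppf), K3PO4, DMF/THF/H2O, rt), with retention of the (Z)-geometry, to the α-hydroxy ester diol F4.
- Only the chelating α-hydroxy ester of F4 is then oxidised, by vanadium-catalysed aerobic oxidation (VO(OiPr)3 5 mol %, O2, MeCN, rt), to give 9.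

**Step 8 (allylic oxidation).** Conversion is moderate, over-oxidation to the enal is likely, and competing attack at other allylic positions is possible. The fallback sets out from 16 and comes back at 17. The prenyl terminus undergoes cross-metathesis with methacrolein (10 equiv), using the second-generation Hoveyda–Grubbs catalyst RuCl2(H2IMes)(=CH-C6H4-2-OiPr) at 5 mol % in CH2Cl2 at 40 °C. This gives the (E)-enal F5. The aldehyde is then reduced in the presence of the hindered aryl ketone with NaBH4 (0.5 equiv, EtOH, −78 °C) to give 17.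

## Further compounds
F1 | step 7 | racemic 2-(trimethylsilyl)ethyl 2-(2-{2,5-bis[(tert-butyldimethylsilyl)oxy]phenyl}-2-oxoethyl)-6-(4-methylpent-3-en-1-yl)-2,3,4,7-tetrahydrooxepine-2-carboxylate | CC(C)=CCCC1=CCCC(CC(=O)c2cc(O[Si](C)(C)C(C)(C)C)ccc2O[Si](C)(C)C(C)(C)C)(C(=O)OCC[Si](C)(C)C)OC1
F2 | step 7 | (2S)-enantiomer of 16 | CC(C)=CCCC1=CCC[C@](CC(=O)c2cc(O[Si](C)(C)C(C)(C)C)ccc2O[Si](C)(C)C(C)(C)C)(C(=O)OCC[Si](C)(C)C)OC1
F3 | step 3 | 2-(trimethylsilyl)ethyl 4-(9-borabicyclo[3.3.1]nonan-9-yl)-2-[(9-borabicyclo[3.3.1]nonan-9-yl)oxy]butanoate | C[Si](C)(C)CCOC(=O)C(OB1C2CCCC1CCC2)CCB1C2CCCC1CCC2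
F4 | step 3 | 2-(trimethylsilyl)ethyl (5Z)-2-hydroxy-6-(hydroxymethyl)-10-methylundeca-5,9-dienoate | OC/C(CCC=C(C)C)=C\CCC(O)C(=O)OCC[Si](C)(C)C
F5 | step 8 | 2-(trimethylsilyl)ethyl (2R)-2-(2-{2,5-bis[(tert-butyldimethylsilyl)oxy]phenyl}-2-oxoethyl)-6-[(3E)-4-methyl-5-oxopent-3-en-1-yl]-2,3,4,7-tetrahydrooxepine-2-carboxylate | C/C(=C\CCC1=CCC[C@@](CC(=O)c2cc(O[Si](C)(C)C(C)(C)C)ccc2O[Si](C)(C)C(C)(C)C)(C(=O)OCC[Si](C)(C)C)OC1)C=O
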